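## Structural features

The target is a stilbenoid trimer built from two 2,3-diaryl-2,3-dihydrobenzofurans. Unit 1 (O1, C2, C3, benzo ring A) carries ring B (4-hydroxyphenyl) on C2, a free hydroxyl on C4 and the (E)-4-hydroxystyryl group (ring C) on C6. Unit 2 (O1′, C2′, C3′, benzo ring D) carries ring F (2,4-dihydroxyphenyl) on C2′, ring E (3,5-dihydroxyphenyl) on C3′ and a free hydroxyl on C4′. The units are joined by the single bond C3–C6′, so ring D is both the benzo ring of unit 2 and the C3 aryl group of unit 1. There are four stereocentres in two adjacent pairs, C2/C3 and C2′/C3′, all S and each pair trans; ring D separates the pairs, so neither can direct the other. The benzylic ether bonds C2–O1 and especially C2′–O1′ (next to the ortho/para-oxygenated ring F) ionise under acid, the stilbene rules out hydrogenolysis and electrophilic halogen, and eight free phenols rule out late oxidants. That lability also means C2 and C2′ can settle to the trans arrangement, so the centres that must be set kinetically are the methine carbons C3 and C3′. The real difficulty is the absolute configuration at C3 and C3′ together with the 1,3,5-pattern of rings A and D (oxygen on C4/C4′ and C7a/C7a′, carbon on C6/C6′). In ring D, C7a′ and C3a′ are bridged by the three-atom chain O1′–C2′–C3′, so the ring can be assembled from an alkynyl ether on O1′, an alkyne on C3′ and a third alkyne that brings C5′ and C6′. Ring A has the same relation through O1–C2–C3.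

## Logic of the disconnections

32 to 31: the six aryl O–CH2OMe bonds on rings B, C, E and F are cut. Acetal protection is chosen over methyl ethers because it leaves under dilute protic acid, whereas boron-halide cleavage of eight methyl ethers would ionise C2–O1 and C2′–O1′. The forward step must remove six acetals without opening either furan ring irreversibly.

31 to 29: the C4–O and C4′–O bonds are traced back to C4–Si and C4′–Si. The silicon atoms are the regiocontrol elements of both cycloadditions, so the two hydroxyls come from one oxidation. A benzyl(dimethyl)silyl group replaces trimethylsilyl because it can be oxidised by attack at silicon. Ipso-iododesilylation at C4/C4′ (meta to the ring oxygen, hence not activated) would lose to iodination of the resorcinol-type rings. The silyl groups must survive every earlier step and the oxidation must spare the stilbene.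

29 to 28 and 25: bonds C3a–C7a, C4–C5 and C6–C7 are cut, which removes ring A, the oxygen ring of unit 1 and the stilbene in one operation. The forward step needs the styryl-bearing carbon at C6 and reaction at the alkyne, not the alkene, of 25.

28 to 22: the O1–C(sp) bond is cut, removing the two-carbon ethynyl unit. The forward step must put an alkyne on a secondary benzylic oxygen without epimerising the acidic C3–H.

22 to 19 and 20: the C2–C3 bond is cut, giving an aldehyde and a propargylic electrophile. The forward step must transfer chirality from the propargylic carbon to C3 and set C2 anti to it.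

19 to 18 to 17 and 3; 17 to 16: the sulfonate and then the bond between the carbinol carbon and the alkyne are cut, and the aldehyde is traced to its acetal. One catalytic asymmetric alkynylation creates the centre that becomes C3; it must be catalyst-controlled because the unit 2 centres are remote.

16 to 14 and 15: bonds C3a′–C7a′, C4′–C5′ and C6′–C7′ are cut. This removes ring D and the oxygen ring of unit 2 and leaves an open-chain diyne whose two stereocentres are already in place. The forward step needs regiocontrol of the third alkyne and a catalyst that works at room temperature.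

14 to 11, 11 to 7 and 9, 7 to 6 to 5 and 3: the same three cuts as in unit 1 (O–C(sp), C2′–C3′, carbinol–alkyne) lead to two protected dihydroxybenzaldehydes and one silylacetylene.

25 to 24 to 20 and 23; 3 to 1 and 2; 5 to 4; 9 to 8: the enyne is cut at its C=C bond, the silylacetylene at Si–C(sp), and the two aldehydes at their acetal C–O bonds, which reaches catalogue compounds.

## Other disconnections considered

Alternative 1: The cut is at C3′–ring E and C2′–ring F, with ring D bought as a symmetrical 2,6-dioxygenated arene. In the forward step the alkenylboronate A2 and the aryllithium A3 form an ate complex. With Pd(OAc)2, a MandyPhos ligand and the triflate A4, ring F should shift from boron to C2′ anti to palladium on C3′, and reductive elimination should join ring E to C3′, giving A1. Oxidation of C–B with retention and closure of O1′–C2′ with inversion (or through the benzylic cation) would then give the trans ring.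
- In favour: both unit 2 stereocentres come from one catalyst-controlled step on achiral pieces, ring D needs no regiocontrol, and no C–Si to C–O exchange is required. On these three points it is the better plan.
- Against: a β-aryl alkenylboronate with two ortho substituents is a poor substrate for the metallate shift, and direct cross-coupling competes. An electron-rich migrating group and an electron-rich triflate both slow the cycle. The benzylic boronate next to ring F is prone to protodeboronation and elimination.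
- Comparison: step count for unit 2 is about equal. Mechanistic risk is comparable. The method does nothing for unit 1, whereas the cycloaddition serves both units.

Alternative 2: The cut is the ipso–ortho bond of ring E. In the forward step Et3N should fold the chain of A6 by aldol condensation of the dioxinone α-carbon onto the C3′-bound ketone and aromatise it to A5.
- In favour: the conditions are mild and metal-free, the oxygen pattern of ring E is built in, and C3′ sits α to a ketone before folding, so it can settle trans to a fixed C2′. On mildness of the ring-forming event it is the equal or the better of the chosen plan.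
- Against: it constructs the one ring that can be bought as a simple aldehyde. It needs a multi-step chain assembly, then hydrolysis and decarboxylation of the resorcylate. The C3′ enolate can expel the C2′ oxygen and so endanger both centres.
- Comparison: it is weaker on step economy and strategic value, because ring D, the C4′ oxygen and unit 1 remain unsolved.

Alternative 3: The cut is O1–C2 of unit 1, made in the forward direction from the spirocyclopropane A8. Sc(OTf)3 should open the bond to the carbon bearing the 4-methoxyphenyl donor and a dione oxygen should close on it (Cloke–Wilson-type ring expansion), giving A7.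
- In favour: it is convergent, with unit 2 entering as an aryl group on the cyclopropane. The C4 oxygen is present from the start and the donor aryl fixes the direction of opening. It avoids a second labile alkynyl ether and a late C–Si oxidation, and on these points it is the better plan.
- Against: ring A arrives as a cyclohexenone and must be dehydrogenated in the presence of a stilbene and electron-rich rings. The C6 centre is made and then destroyed. The absolute configuration at C3 rests on an enantioselective cyclopropanation with little substrate help. The Lewis acid meets the acid-sensitive C2′–O1′ bond.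
- Comparison: step count is similar; stereocontrol at C3 is less secure than chirality transfer from a propargylic alcohol.

Key step: step 8

Remarks before the steps:
- Abbreviations in names: MOM = methoxymethyl; BDMS = benzyl(dimethyl)silyl; ArB = 4-(methoxymethoxy)phenyl; ArE = 3,5-bis(methoxymethoxy)phenyl; ArF = 2,4-bis(methoxymethoxy)phenyl; U2 = (2S,3S)-4-BDMS-2-ArF-3-ArE-2,3-dihydro-1-benzofuran-6-yl.
- Structure check: the configurations of the diyne 14 and the cycloadduct 16 were checked against the target atom by atom. Both carry S at each of the two adjacent centres, the anti open-chain isomer maps onto the trans ring, the silyl group sits on C4′ and the acetal on C6′. No descriptor had to be changed.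
- Assumption: 1, 2, 15, 20 and 23 are taken as catalogue reagents (23 is otherwise one Arbuzov step from 3-bromo-1-(trimethylsilyl)propyne and triethyl phosphite).
- Assumption: the (S,S) ligand in steps 3 and 10 is taken to give the (R)-carbinol by analogy with the facial preference of this catalyst for aldehydes. The sense is to be confirmed on 6 by Mosher ester analysis, and the mirror-image ligand is used if it is the opposite.
- Assumption: the chirality transfer in steps 6 and 12 is assigned on the accepted course (anti SN2′ by palladium, retention in the transfer to indium, cyclic SE2′ addition), which amounts to inversion at the propargylic carbon.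

## Route

Step 1
Reactants: 1 ethynylmagnesium bromide; 2 benzylchlorodimethylsilane
Product: 3 benzyl(ethynyl)dimethylsilane
Conditions: THF, 0 °C → rt, 2 added to excess 1
Reagents that add atoms: none
Why: Substitution at silicon by an alkynyl Grignard reagent; the excess of 1 keeps double silylation low.

Step 2
Reactants: 4 3,5-dihydroxybenzaldehyde
Product: 5 3,5-bis(methoxymethoxy)benzaldehyde
Conditions: MOMCl, K2CO3, acetone, 0 °C → reflux
Reagents that add atoms: chloromethyl methyl ether, COCCl
Why: Williamson-type O-alkylation of both phenoxides; the acetals tolerate organometallic reagents, hydride bases and fluoride and leave under dilute acid.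

Step 3
Reactants: 5 3,5-bis(methoxymethoxy)benzaldehyde; 3 benzyl(ethynyl)dimethylsilane
Product: 6 (1R)-3-[benzyl(dimethyl)silyl]-1-[3,5-bis(methoxymethoxy)phenyl]prop-2-yn-1-ol
Conditions: Me2Zn, (S,S)-ProPhenol (10 mol %), Ph3PO (20 mol %), toluene, 4 °C; aq. NH4Cl
Reagents that add atoms: none
Why: Catalytic asymmetric alkynylation of an aromatic aldehyde by the zinc acetylide of 3 inside the dinuclear zinc–ProPhenol pocket. The ligand enantiomer fixes the attacked face and should give the (R)-carbinol, whose chirality is later relayed to C3′.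

Step 4
Reactants: 6 (1R)-3-[benzyl(dimethyl)silyl]-1-[3,5-bis(methoxymethoxy)phenyl]prop-2-yn-1-ol
Product: 7 (1R)-3-[benzyl(dimethyl)silyl]-1-[3,5-bis(methoxymethoxy)phenyl]prop-2-yn-1-yl methanesulfonate
Conditions: Ms2O, Et3N, CH2Cl2, −40 °C; cold work-up, used at once
Reagents that add atoms: methanesulfonic anhydride, CS(=O)(=O)OS(C)(=O)=O
Why: O-sulfonylation with retention at carbon. The anhydride is used so that no chloride is present to displace the benzylic propargylic mesylate.

Step 5
Reactants: 8 2,4-dihydroxybenzaldehyde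
Product: 9 2,4-bis(methoxymethoxy)benzaldehyde
Conditions: MOMCl, K2CO3, acetone, 0 °C → reflux
Reagents that add atoms: chloromethyl methyl ether, COCCl
Why: Williamson-type O-alkylation; heating is needed for the hydrogen-bonded ortho hydroxyl.

Step 6
Reactants: 7 (1R)-3-[benzyl(dimethyl)silyl]-1-[3,5-bis(methoxymethoxy)phenyl]prop-2-yn-1-yl methanesulfonate; 9 2,4-bis(methoxymethoxy)benzaldehyde
Product: 11 (1S,2S)-4-[benzyl(dimethyl)silyl]-1-[2,4-bis(methoxymethoxy)phenyl]-2-[3,5-bis(methoxymethoxy)phenyl]but-3-yn-1-ol, via allenylindium reagent 10 (not isolated)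
Conditions: Pd(dppf)Cl2 (5 mol %), InI (1.5 equiv), THF–HMPA (3:1), 0 °C → rt
Reagents that add atoms: none
Why: Propargylation of an aldehyde through a transient allenylindium reagent: zerovalent palladium formed in situ displaces the mesylate anti (SN2′), InI takes over the allenyl group with retention, and 10 adds to 9 through a cyclic SE2′ transition state on the indium face. The net inversion at the propargylic carbon turns (R) into (S) at the future C3′. The aldehyde aryl group lies away from the allenyl aryl group, which should give the anti (1S) carbinol, the future C2′.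

Step 7
Reactants: 11 (1S,2S)-4-[benzyl(dimethyl)silyl]-1-[2,4-bis(methoxymethoxy)phenyl]-2-[3,5-bis(methoxymethoxy)phenyl]but-3-yn-1-ol
Product: 14 benzyl{(3S,4S)-4-[2,4-bis(methoxymethoxy)phenyl]-3-[3,5-bis(methoxymethoxy)phenyl]-4-(ethynyloxy)but-1-yn-1-yl}dimethylsilane, via dichlorovinyl ether 12 (not isolated), via lithium alkynyl ether 13 (not isolated)
Conditions: KH, THF, 0 °C; Cl2C=CHCl, −40 °C → rt; n-BuLi (2.4 equiv), −78 → −40 °C; H2O, −78 °C; kept below 0 °C and used at once
Reagents that add atoms: trichloroethylene, ClC=C(Cl)Cl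
Why: Alkynyl ether synthesis from an alkoxide and trichloroethylene: the alkoxide adds to dichloroacetylene formed in the flask to give 12, n-BuLi removes HCl and exchanges the remaining chlorine for lithium to give 13, and water protonates it. No bond to C2′ or C3′ is broken, so both centres are retained if the temperature is kept low.

Step 8
Reactants: 14 benzyl{(3S,4S)-4-[2,4-bis(methoxymethoxy)phenyl]-3-[3,5-bis(methoxymethoxy)phenyl]-4-(ethynyloxy)but-1-yn-1-yl}dimethylsilane; 15 3,3-diethoxyprop-1-yne
Product: 16 benzyl{(2S,3S)-2-[2,4-bis(methoxymethoxy)phenyl]-3-[3,5-bis(methoxymethoxy)phenyl]-6-(diethoxymethyl)-2,3-dihydro-1-benzofuran-4-yl}dimethylsilane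
Conditions: Cp*RuCl(cod) (10 mol %), 15 (3 equiv), ClCH2CH2Cl, rt, 14 added slowly
Reagents that add atoms: none
Why: Cp*RuCl(cod) loses cyclooctadiene, binds both triple bonds of 14 and couples them oxidatively to a ruthenacyclopentadiene, which forms C3a′–C7a′ and so closes the five-membered oxygen ring across the O1′–C2′–C3′ tether; 15 then inserts and reductive elimination forms C6′–C7′ and C4′–C5′, closing ring D as a benzene ring in a formal [2+2+2] sense. The closest known reaction is the Cp*RuCl(cod)-catalysed cycloaddition of ether- or amine-tethered 1,6-diynes with terminal alkynes, together with rhodium-catalysed cycloadditions of diynes in which one arm is an alkynyl ether or an ynamide. The oxygen ring is closed by metallacycle formation on a three-atom tether, and ring D by two-bond annulation of the metallacycle with the third alkyne. No stereocentre is created; C2′ and C3′ lie on the tether, keep all their bonds and keep the trans (2S,3S) relation set in step 6. Three selectivities are needed: the regiochemistry of 15, secured by the silyl group on the C4′ terminus, which lets 15 enter at the unsubstituted C7′ side and puts the acetal carbon on C6′, meta to silicon; cross- over homo-coupling, secured by slow addition of 14 to an excess of 15; and survival of the benzylic alkynyl ether, secured by a neutral catalyst that turns over at room temperature.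

Step 9
Reactants: 16 benzyl{(2S,3S)-2-[2,4-bis(methoxymethoxy)phenyl]-3-[3,5-bis(methoxymethoxy)phenyl]-6-(diethoxymethyl)-2,3-dihydro-1-benzofuran-4-yl}dimethylsilane
Product: 17 (2S,3S)-4-[benzyl(dimethyl)silyl]-2-[2,4-bis(methoxymethoxy)phenyl]-3-[3,5-bis(methoxymethoxy)phenyl]-2,3-dihydro-1-benzofuran-6-carbaldehyde
Conditions: PPTS (10 mol %), acetone–H2O (10:1), rt
Reagents that add atoms: water, O
Why: Acid-catalysed hydrolysis of an aryl diethyl acetal, which is far more labile than the aryl MOM ethers or the benzylic ring ether at this acidity.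

Step 10
Reactants: 17 (2S,3S)-4-[benzyl(dimethyl)silyl]-2-[2,4-bis(methoxymethoxy)phenyl]-3-[3,5-bis(methoxymethoxy)phenyl]-2,3-dihydro-1-benzofuran-6-carbaldehyde; 3 benzyl(ethynyl)dimethylsilane
Product: 18 (1R)-3-[benzyl(dimethyl)silyl]-1-U2-prop-2-yn-1-ol
Conditions: Me2Zn, (S,S)-ProPhenol (10 mol %), Ph3PO (20 mol %), toluene, 4 °C; aq. NH4Cl
Reagents that add atoms: none
Why: The same catalytic asymmetric alkynylation as in step 3. The unit 2 centres are five or more bonds away, so the ligand alone should set the (R)-carbinol that is relayed to C3.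

Step 11
Reactants: 18 (1R)-3-[benzyl(dimethyl)silyl]-1-U2-prop-2-yn-1-ol
Product: 19 (1R)-3-[benzyl(dimethyl)silyl]-1-U2-prop-2-yn-1-yl methanesulfonate
Conditions: Ms2O, Et3N, CH2Cl2, −40 °C; cold work-up, used at once
Reagents that add atoms: methanesulfonic anhydride, CS(=O)(=O)OS(C)(=O)=O
Why: O-sulfonylation with retention, chloride-free as in step 4.

Step 12
Reactants: 19 (1R)-3-[benzyl(dimethyl)silyl]-1-U2-prop-2-yn-1-yl methanesulfonate; 20 4-(methoxymethoxy)benzaldehyde
Product: 22 (1S,2S)-4-[benzyl(dimethyl)silyl]-1-[4-(methoxymethoxy)phenyl]-2-U2-but-3-yn-1-ol, via allenylindium reagent 21 (not isolated)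
Conditions: Pd(dppf)Cl2 (5 mol %), InI (1.5 equiv), 20 (2 equiv), THF–HMPA (3:1), 0 °C → rt
Reagents that add atoms: none
Why: The same allenylindium propargylation as in step 6. Net inversion at the propargylic carbon gives (S) at the future C3, and the cyclic SE2′ transition state should give the anti (1S) carbinol, the future C2.

Step 13
Reactants: 20 4-(methoxymethoxy)benzaldehyde; 23 diethyl [3-(trimethylsilyl)prop-2-yn-1-yl]phosphonate
Product: 24 trimethyl{(E)-4-[4-(methoxymethoxy)phenyl]but-3-en-1-yn-1-yl}silane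
Conditions: LiN(SiMe3)2, THF, −78 → 0 °C
Reagents that add atoms: none
Why: Horner–Wadsworth–Emmons olefination with a propargylic phosphonate anion, which should favour the (E)-alkene with an aromatic aldehyde.

Step 14
Reactants: 24 trimethyl{(E)-4-[4-(methoxymethoxy)phenyl]but-3-en-1-yn-1-yl}silane
Product: 25 1-[(E)-but-1-en-3-yn-1-yl]-4-(methoxymethoxy)benzene
Conditions: K2CO3 (0.2 equiv), MeOH, rt
Reagents that add atoms: none
Why: Base-catalysed methanolysis of an alkynyl–SiMe3 bond; the alkene geometry is not touched.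

Step 15
Reactants: 22 (1S,2S)-4-[benzyl(dimethyl)silyl]-1-[4-(methoxymethoxy)phenyl]-2-U2-but-3-yn-1-ol
Product: 28 benzyl{(3S,4S)-4-(ethynyloxy)-4-[4-(methoxymethoxy)phenyl]-3-U2-but-1-yn-1-yl}dimethylsilane, via dichlorovinyl ether 26 (not isolated), via lithium alkynyl ether 27 (not isolated)
Conditions: KH, THF, 0 °C; Cl2C=CHCl, −40 °C → rt; n-BuLi (2.4 equiv), −78 → −40 °C; H2O, −78 °C; kept below 0 °C and used at once
Reagents that add atoms: trichloroethylene, ClC=C(Cl)Cl
Why: The same alkynyl ether synthesis as in step 7; the aryl–silicon bond on ring D and the acetals are inert to KH and to n-BuLi at −78 °C.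

Step 16
Reactants: 28 benzyl{(3S,4S)-4-(ethynyloxy)-4-[4-(methoxymethoxy)phenyl]-3-U2-but-1-yn-1-yl}dimethylsilane; 25 1-[(E)-but-1-en-3-yn-1-yl]-4-(methoxymethoxy)benzene
Product: 29 (2S,3S)-4-[benzyl(dimethyl)silyl]-2-[4-(methoxymethoxy)phenyl]-6-{(E)-2-[4-(methoxymethoxy)phenyl]ethenyl}-3-U2-2,3-dihydro-1-benzofuran
Conditions: Cp*RuCl(cod) (10 mol %), 25 (3 equiv), ClCH2CH2Cl, rt, 28 added slowly
Reagents that add atoms: none
Why: The same ruthenium-catalysed [2+2+2] cycloaddition as in step 8, now forming C3a–C7a, C4–C5 and C6–C7 and closing ring A and the oxygen ring of unit 1. The silyl terminus sends the styryl-bearing carbon to C6, and the terminal alkyne of 25 should react in preference to its conjugated alkene. C2 and C3 are spectators.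

Step 17
Reactants: 29 (2S,3S)-4-[benzyl(dimethyl)silyl]-2-[4-(methoxymethoxy)phenyl]-6-{(E)-2-[4-(methoxymethoxy)phenyl]ethenyl}-3-U2-2,3-dihydro-1-benzofuran
Product: 31 (2S,3S)-3-{(2S,3S)-2-[2,4-bis(methoxymethoxy)phenyl]-3-[3,5-bis(methoxymethoxy)phenyl]-4-hydroxy-2,3-dihydro-1-benzofuran-6-yl}-2-[4-(methoxymethoxy)phenyl]-6-{(E)-2-[4-(methoxymethoxy)phenyl]ethenyl}-2,3-dihydro-1-benzofuran-4-ol, via bis-silanol 30 (not isolated)
Conditions: TBAF (6 equiv), THF, 0 °C → rt; then KHCO3, 30% H2O2, MeOH, 40 °C
Reagents that add atoms: hydrogen peroxide, OO; water, O (silanol oxygens of 30 only)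
Why: Tamao–Fleming oxidation: fluoride expels the benzyl group from each silicon to give the silanols 30, and peroxide then moves each aryl group from silicon to oxygen at the same carbon. The oxidant attacks silicon, not carbon, so the electron-rich rings and the stilbene should be left alone.

Step 18
Reactants: 31 (2S,3S)-3-{(2S,3S)-2-[2,4-bis(methoxymethoxy)phenyl]-3-[3,5-bis(methoxymethoxy)phenyl]-4-hydroxy-2,3-dihydro-1-benzofuran-6-yl}-2-[4-(methoxymethoxy)phenyl]-6-{(E)-2-[4-(methoxymethoxy)phenyl]ethenyl}-2,3-dihydro-1-benzofuran-4-ol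
Product: 32 (2S,3S)-3-[(2S,3S)-2-(2,4-dihydroxyphenyl)-3-(3,5-dihydroxyphenyl)-4-hydroxy-2,3-dihydro-1-benzofuran-6-yl]-2-(4-hydroxyphenyl)-6-[(E)-2-(4-hydroxyphenyl)ethenyl]-2,3-dihydro-1-benzofuran-4-ol
Conditions: HCl (3 M aq.), MeOH–THF (1:1), rt, argon, dark
Reagents that add atoms: none
Why: Acid-catalysed acetal exchange removes the six MOM groups, with methanol trapping the formaldehyde equivalents as dimethoxymethane. Any ionisation at C2–O1 or C2′–O1′ recloses to the trans rings, which are the thermodynamic isomers.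

## Compound list

1 | ethynylmagnesium bromide | C#C[Mg]Br | starting material
2 | benzylchlorodimethylsilane | C[Si](C)(Cl)Cc1ccccc1 | starting material
3 | benzyl(ethynyl)dimethylsilane | C#C[Si](C)(C)Cc1ccccc1 | intermediate
4 | 3,5-dihydroxybenzaldehyde | O=Cc1cc(O)cc(O)c1 | starting material
5 | 3,5-bis(methoxymethoxy)benzaldehyde | O=Cc1cc(OCOC)cc(OCOC)c1 | intermediate
6 | (1R)-3-BDMS-1-ArE-prop-2-yn-1-ol | O[C@@H](C#C[Si](C)(C)Cc1ccccc1)c1cc(OCOC)cc(OCOC)c1 | intermediate
7 | (1R)-3-BDMS-1-ArE-prop-2-yn-1-yl methanesulfonate | CS(=O)(=O)O[C@@H](C#C[Si](C)(C)Cc1ccccc1)c1cc(OCOC)cc(OCOC)c1 | intermediate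
8 | 2,4-dihydroxybenzaldehyde | O=Cc1ccc(O)cc1O | starting material
9 | 2,4-bis(methoxymethoxy)benzaldehyde | O=Cc1ccc(OCOC)cc1OCOC | intermediate
10 | (P)-[1-BDMS-3-ArE-propa-1,2-dien-1-yl](iodo)indium methanesulfonate, trivalent indium | I[In](OS(C)(=O)=O)C([Si](C)(C)Cc1ccccc1)=[C@@]=C([H])c1cc(OCOC)cc(OCOC)c1 | intermediate (not isolated)
11 | (1S,2S)-4-BDMS-1-ArF-2-ArE-but-3-yn-1-ol (anti) | O[C@H](c1ccc(OCOC)cc1OCOC)[C@H](C#C[Si](C)(C)Cc1ccccc1)c1cc(OCOC)cc(OCOC)c1 | intermediate
12 | (E)-1,2-dichlorovinyl ether of 11 | Cl/C=C(/Cl)O[C@H](c1ccc(OCOC)cc1OCOC)[C@H](C#C[Si](C)(C)Cc1ccccc1)c1cc(OCOC)cc(OCOC)c1 | intermediate (not isolated)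
13 | 2-lithioethynyl ether of 11 | [Li]C#CO[C@H](c1ccc(OCOC)cc1OCOC)[C@H](C#C[Si](C)(C)Cc1ccccc1)c1cc(OCOC)cc(OCOC)c1 | intermediate (not isolated)
14 | ethynyl ether of 11: benzyl[(3S,4S)-4-ArF-3-ArE-4-(ethynyloxy)but-1-yn-1-yl]dimethylsilane | C#CO[C@H](c1ccc(OCOC)cc1OCOC)[C@H](C#C[Si](C)(C)Cc1ccccc1)c1cc(OCOC)cc(OCOC)c1 | intermediate
15 | 3,3-diethoxyprop-1-yne | C#CC(OCC)OCC | starting material
16 | (2S,3S)-4-BDMS-2-ArF-3-ArE-6-(diethoxymethyl)-2,3-dihydro-1-benzofuran (trans) | CCOC(OCC)c1cc([Si](C)(C)Cc2ccccc2)c2c(c1)O[C@H](c1ccc(OCOC)cc1OCOC)[C@H]2c1cc(OCOC)cc(OCOC)c1 | intermediate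
17 | (2S,3S)-4-BDMS-2-ArF-3-ArE-2,3-dihydro-1-benzofuran-6-carbaldehyde | O=Cc1cc([Si](C)(C)Cc2ccccc2)c2c(c1)O[C@H](c1ccc(OCOC)cc1OCOC)[C@H]2c1cc(OCOC)cc(OCOC)c1 | intermediate
18 | (1R)-3-BDMS-1-U2-prop-2-yn-1-ol | O[C@@H](C#C[Si](C)(C)Cc1ccccc1)c1cc([Si](C)(C)Cc2ccccc2)c2c(c1)O[C@H](c1ccc(OCOC)cc1OCOC)[C@H]2c1cc(OCOC)cc(OCOC)c1 | intermediate
19 | (1R)-3-BDMS-1-U2-prop-2-yn-1-yl methanesulfonate | CS(=O)(=O)O[C@@H](C#C[Si](C)(C)Cc1ccccc1)c1cc([Si](C)(C)Cc2ccccc2)c2c(c1)O[C@H](c1ccc(OCOC)cc1OCOC)[C@H]2c1cc(OCOC)cc(OCOC)c1 | intermediate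
20 | 4-(methoxymethoxy)benzaldehyde | O=Cc1ccc(OCOC)cc1 | starting material
21 | (P)-[1-BDMS-3-U2-propa-1,2-dien-1-yl](iodo)indium methanesulfonate, trivalent indium | I[In](OS(C)(=O)=O)C([Si](C)(C)Cc1ccccc1)=[C@@]=C([H])c1cc([Si](C)(C)Cc2ccccc2)c2c(c1)O[C@H](c1ccc(OCOC)cc1OCOC)[C@H]2c1cc(OCOC)cc(OCOC)c1 | intermediate (not isolated)
22 | (1S,2S)-4-BDMS-1-ArB-2-U2-but-3-yn-1-ol (anti) | O[C@H](c1ccc(OCOC)cc1)[C@H](C#C[Si](C)(C)Cc1ccccc1)c1cc([Si](C)(C)Cc2ccccc2)c2c(c1)O[C@H](c1ccc(OCOC)cc1OCOC)[C@H]2c1cc(OCOC)cc(OCOC)c1 | intermediate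
23 | diethyl [3-(trimethylsilyl)prop-2-yn-1-yl]phosphonate | CCOP(=O)(OCC)CC#C[Si](C)(C)C | starting material
24 | trimethyl{(E)-4-[4-(methoxymethoxy)phenyl]but-3-en-1-yn-1-yl}silane | C[Si](C)(C)C#C/C=C/c1ccc(OCOC)cc1 | intermediate
25 | 1-[(E)-but-1-en-3-yn-1-yl]-4-(methoxymethoxy)benzene | C#C/C=C/c1ccc(OCOC)cc1 | intermediate
26 | (E)-1,2-dichlorovinyl ether of 22 | Cl/C=C(/Cl)O[C@H](c1ccc(OCOC)cc1)[C@H](C#C[Si](C)(C)Cc1ccccc1)c1cc([Si](C)(C)Cc2ccccc2)c2c(c1)O[C@H](c1ccc(OCOC)cc1OCOC)[C@H]2c1cc(OCOC)cc(OCOC)c1 | intermediate (not isolated)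
27 | 2-lithioethynyl ether of 22 | [Li]C#CO[C@H](c1ccc(OCOC)cc1)[C@H](C#C[Si](C)(C)Cc1ccccc1)c1cc([Si](C)(C)Cc2ccccc2)c2c(c1)O[C@H](c1ccc(OCOC)cc1OCOC)[C@H]2c1cc(OCOC)cc(OCOC)c1 | intermediate (not isolated)
28 | ethynyl ether of 22: benzyl[(3S,4S)-4-(ethynyloxy)-4-ArB-3-U2-but-1-yn-1-yl]dimethylsilane | C#CO[C@H](c1ccc(OCOC)cc1)[C@H](C#C[Si](C)(C)Cc1ccccc1)c1cc([Si](C)(C)Cc2ccccc2)c2c(c1)O[C@H](c1ccc(OCOC)cc1OCOC)[C@H]2c1cc(OCOC)cc(OCOC)c1 | intermediate
29 | (2S,3S)-4-BDMS-2-ArB-6-[(E)-2-ArB-ethenyl]-3-U2-2,3-dihydro-1-benzofuran | COCOc1ccc(/C=C/c2cc([Si](C)(C)Cc3ccccc3)c3c(c2)O[C@H](c2ccc(OCOC)cc2)[C@H]3c2cc([Si](C)(C)Cc3ccccc3)c3c(c2)O[C@H](c2ccc(OCOC)cc2OCOC)[C@H]3c2cc(OCOC)cc(OCOC)c2)cc1 | intermediate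
30 | analogue of 29 with hydroxy(dimethyl)silyl groups on C4 and C4′ | COCOc1ccc(/C=C/c2cc([Si](C)(C)O)c3c(c2)O[C@H](c2ccc(OCOC)cc2)[C@H]3c2cc([Si](C)(C)O)c3c(c2)O[C@H](c2ccc(OCOC)cc2OCOC)[C@H]3c2cc(OCOC)cc(OCOC)c2)cc1 | intermediate (not isolated)
31 | hexakis(MOM) ether of 32 with free C4–OH and C4′–OH, (2S,3S,2′S,3′S) | COCOc1ccc(/C=C/c2cc(O)c3c(c2)O[C@H](c2ccc(OCOC)cc2)[C@H]3c2cc(O)c3c(c2)O[C@H](c2ccc(OCOC)cc2OCOC)[C@H]3c2cc(OCOC)cc(OCOC)c2)cc1 | intermediate
32 | (2S,3S)-3-[(2S,3S)-2-(2,4-dihydroxyphenyl)-3-(3,5-dihydroxyphenyl)-4-hydroxy-2,3-dihydro-1-benzofuran-6-yl]-2-(4-hydroxyphenyl)-6-[(E)-2-(4-hydroxyphenyl)ethenyl]-2,3-dihydro-1-benzofuran-4-ol | Oc1ccc(/C=C/c2cc(O)c3c(c2)O[C@H](c2ccc(O)cc2)[C@H]3c2cc(O)c3c(c2)O[C@H](c2ccc(O)cc2O)[C@H]3c2cc(O)cc(O)c2)cc1 | target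

## Step count and least certain steps

Total step count: 18. Longest linear sequence: 14 steps (2, 3, 4, 6, 7, 8, 9, 10, 11, 12, 15, 16, 17, 18).

Step 8 (key step; step 16 shares the risk). The alkynyl ether arm may be lost before the metallacycle forms: by retro-ene expulsion of ketene through the weak C3′–H bond, or by diversion of the terminal alkoxyalkyne into a ruthenium vinylidene. Cyclodimerisation of the diyne may also compete. A cationic rhodium catalyst such as [Rh(cod)2]BF4 with BINAP is the first change of conditions. The fallback leaves the route at 11 and returns at 17, with no alkynyl ether. 11 is silylated with chloro(ethynyl)dimethylsilane and imidazole to the ethynyl(dimethyl)silyl ether F1, a silicon-tethered diyne. Cycloaddition of F1 with 15 under Cp*RuCl(cod) or RhCl(PPh3)3 should give the benzo-fused oxasiline F2, with the acetal again meta to the benzylsilyl group. Fluoride-free oxidation (H2O2, KHCO3, MeOH–THF) attacks only the oxygen-bearing silicon and releases the phenol–alcohol F3. A sulfonic acid in wet CH2Cl2 then ionises the benzylic alcohol next to ring F, the C7a′ phenol captures the cation to give the trans ring, and the acetal is hydrolysed in the same operation to 17.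

Step 7 (step 15 shares the risk). The potassium alkoxide may fragment by retro-propargylation and recombine with loss of configuration, the alkynyl silyl group may migrate to the alkoxide, and n-BuLi may deprotonate C3′–H. The fallback leaves at 11 and returns at 14 without forming a potassium alkoxide. 11 is formylated with acetic formic anhydride and pyridine to the formate F4. Dichloromethylenation with PPh3 and CCl4 in THF gives the 2,2-dichlorovinyl ether F5. n-BuLi at −78 °C converts F5 into 13, and protonation gives 14.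

Step 6 (step 12 shares the risk). Diastereoselectivity may be poor because the ortho acetal oxygen of 9 can chelate indium, and enantiopurity may erode through ionisation of the mesylate or equilibration of the allenylpalladium species. The fallback uses the lability of C2′ and sets out from 11 mixed with its syn epimer F6. The mixture is taken through step 7, giving the dichlorovinyl ether F7, the lithium alkynyl ether F8 and the ethynyl ether F9 alongside 12–14. Step 8 then gives the cis cycloadduct F10 alongside 16. Step 9 is run with camphorsulfonic acid in wet CH2Cl2, which opens and recloses the C2′–O1′ bond to the thermodynamic trans ring while hydrolysing the acetal. Both series converge on 17. This does not repair a loss of enantiopurity at C3′, which must be checked on 11.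

Step 16. The conjugated alkene of 25 may enter the metallacycle, or the enyne may oligomerise. The fallback leaves at 28 and returns at 29. Cycloaddition of 28 with 15, as in step 8, gives the acetal F11, and PPTS in wet acetone gives the aldehyde F12. Horner–Wadsworth–Emmons olefination with the phosphonate F13 (from diethyl (4-hydroxybenzyl)phosphonate and MOMCl) and KOtBu in THF then builds the (E)-stilbene of 29.

Step 17. Fluoride may cleave the aryl–silicon bonds by protodesilylation, and the hindered silanols may condense to disiloxanes that oxidise slowly. The fallback leaves at 30, isolated after the fluoride stage, and returns at 31. LiAlH4 in THF reduces the silanols (or their disiloxanes) to the bis(dimethylsilyl) compound F14. The Si–H bonds of F14 are then oxidised with H2O2 and KHCO3 in MeOH–THF without a fluoride source.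

Step 18. Acid may ionise the benzylic ether bonds with capture by methanol, and formaldehyde equivalents may alkylate the resorcinol rings. The fallback leaves at 31 and returns at 32 without exposing the free polyphenol to acid. The acetals are cleaved with Me3SiBr in CH2Cl2 at −30 °C, and the crude silyl ethers are methanolysed and acetylated (Ac2O, pyridine) to the octaacetate F15. F15 is purified and then deacetylated with catalytic K2CO3 in MeOH under argon.

## Further compounds

F1 | step 8 | benzyl{(3S,4S)-4-ArF-3-ArE-4-[ethynyl(dimethyl)silyloxy]but-1-yn-1-yl}dimethylsilane | C#C[Si](C)(C)O[C@H](c1ccc(OCOC)cc1OCOC)[C@H](C#C[Si](C)(C)Cc1ccccc1)c1cc(OCOC)cc(OCOC)c1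
F2 | step 8 | (3S,4S)-5-BDMS-3-ArF-4-ArE-7-(diethoxymethyl)-1,1-dimethyl-3,4-dihydro-1H-2,1-benzoxasiline | CCOC(OCC)c1cc([Si](C)(C)Cc2ccccc2)c2c(c1)[Si](C)(C)O[C@H](c1ccc(OCOC)cc1OCOC)[C@H]2c1cc(OCOC)cc(OCOC)c1
F3 | step 8 | (1S,2S)-2-[2-BDMS-4-(diethoxymethyl)-6-hydroxyphenyl]-1-ArF-2-ArE-ethan-1-ol | O[C@H](c1ccc(OCOC)cc1OCOC)[C@H](c1c(O)cc(C(OCC)OCC)cc1[Si](C)(C)Cc1ccccc1)c1cc(OCOC)cc(OCOC)c1
F4 | step 7 | (1S,2S)-4-BDMS-1-ArF-2-ArE-but-3-yn-1-yl formate | O=CO[C@H](c1ccc(OCOC)cc1OCOC)[C@H](C#C[Si](C)(C)Cc1ccccc1)c1cc(OCOC)cc(OCOC)c1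
F5 | step 7 | 2,2-dichlorovinyl ether of 11 | ClC(Cl)=CO[C@H](c1ccc(OCOC)cc1OCOC)[C@H](C#C[Si](C)(C)Cc1ccccc1)c1cc(OCOC)cc(OCOC)c1
F6 | step 6 | (1R,2S)-4-BDMS-1-ArF-2-ArE-but-3-yn-1-ol (syn epimer of 11) | O[C@@H](c1ccc(OCOC)cc1OCOC)[C@H](C#C[Si](C)(C)Cc1ccccc1)c1cc(OCOC)cc(OCOC)c1
F7 | step 6 | (E)-1,2-dichlorovinyl ether of F6 | Cl/C=C(/Cl)O[C@@H](c1ccc(OCOC)cc1OCOC)[C@H](C#C[Si](C)(C)Cc1ccccc1)c1cc(OCOC)cc(OCOC)c1
F8 | step 6 | 2-lithioethynyl ether of F6 | [Li]C#CO[C@@H](c1ccc(OCOC)cc1OCOC)[C@H](C#C[Si](C)(C)Cc1ccccc1)c1cc(OCOC)cc(OCOC)c1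
F9 | step 6 | ethynyl ether of F6 | C#CO[C@@H](c1ccc(OCOC)cc1OCOC)[C@H](C#C[Si](C)(C)Cc1ccccc1)c1cc(OCOC)cc(OCOC)c1
F10 | step 6 | (2R,3S)-4-BDMS-2-ArF-3-ArE-6-(diethoxymethyl)-2,3-dihydro-1-benzofuran (cis isomer of 16) | CCOC(OCC)c1cc([Si](C)(C)Cc2ccccc2)c2c(c1)O[C@@H](c1ccc(OCOC)cc1OCOC)[C@H]2c1cc(OCOC)cc(OCOC)c1
F11 | step 16 | (2S,3S)-4-BDMS-2-ArB-6-(diethoxymethyl)-3-U2-2,3-dihydro-1-benzofuran | CCOC(OCC)c1cc([Si](C)(C)Cc2ccccc2)c2c(c1)O[C@H](c1ccc(OCOC)cc1)[C@H]2c1cc([Si](C)(C)Cc2ccccc2)c2c(c1)O[C@H](c1ccc(OCOC)cc1OCOC)[C@H]2c1cc(OCOC)cc(OCOC)c1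
F12 | step 16 | (2S,3S)-4-BDMS-2-ArB-3-U2-2,3-dihydro-1-benzofuran-6-carbaldehyde | O=Cc1cc([Si](C)(C)Cc2ccccc2)c2c(c1)O[C@H](c1ccc(OCOC)cc1)[C@H]2c1cc([Si](C)(C)Cc2ccccc2)c2c(c1)O[C@H](c1ccc(OCOC)cc1OCOC)[C@H]2c1cc(OCOC)cc(OCOC)c1
F13 | step 16 | diethyl [4-(methoxymethoxy)benzyl]phosphonate | CCOP(=O)(OCC)Cc1ccc(OCOC)cc1
F14 | step 17 | analogue of 29 with dimethylsilyl (Si–H) groups on C4 and C4′ | COCOc1ccc(/C=C/c2cc([SiH](C)C)c3c(c2)O[C@H](c2ccc(OCOC)cc2)[C@H]3c2cc([SiH](C)C)c3c(c2)O[C@H](c2ccc(OCOC)cc2OCOC)[C@H]3c2cc(OCOC)cc(OCOC)c2)cc1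
F15 | step 18 | octaacetate of 32 | CC(=O)Oc1ccc(/C=C/c2cc(OC(C)=O)c3c(c2)O[C@H](c2ccc(OC(C)=O)cc2)[C@H]3c2cc(OC(C)=O)c3c(c2)O[C@H](c2ccc(OC(C)=O)cc2OC(C)=O)[C@H]3c2cc(OC(C)=O)cc(OC(C)=O)c2)cc1
A1 | alternative 1 | pinacol [(1R,2S)-1-(2,4-dimethoxyphenyl)-2-(3,5-dimethoxyphenyl)-2-[4-(dimethoxymethyl)-2,6-bis(methoxymethoxy)phenyl]ethyl]boronate | CC1(C)OB(OC1(C)C)[C@@H](c1ccc(OC)cc1OC)[C@H](c1c(OCOC)cc(C(OC)OC)cc1OCOC)c1cc(OC)cc(OC)c1
A2 | alternative 1 | pinacol (E)-2-[4-(dimethoxymethyl)-2,6-bis(methoxymethoxy)phenyl]ethenylboronate | CC1(C)OB(/C=C/c2c(OCOC)cc(C(OC)OC)cc2OCOC)OC1(C)C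
A3 | alternative 1 | 2,4-dimethoxyphenyllithium | [Li]c1ccc(OC)cc1OC
A4 | alternative 1 | 3,5-dimethoxyphenyl trifluoromethanesulfonate | COc1cc(OC)cc(OS(=O)(=O)C(F)(F)F)c1
A5 | alternative 2 | 5-[(2S,3S)-6-bromo-2-(2,4-dimethoxyphenyl)-4-methoxy-2,3-dihydro-1-benzofuran-3-yl]-7-hydroxy-2,2-dimethyl-4H-1,3-benzodioxin-4-one | Brc1cc(OC)c2c(c1)O[C@H](c1ccc(OC)cc1OC)[C@H]2c1cc(O)cc2c1C(=O)OC(C)(C)O2
A6 | alternative 2 | 1-[(2S,3S)-6-bromo-2-(2,4-dimethoxyphenyl)-4-methoxy-2,3-dihydro-1-benzofuran-3-yl]-4-(2,2-dimethyl-4-oxo-4H-1,3-dioxin-6-yl)butane-1,3-dione | Brc1cc(OC)c2c(c1)O[C@H](c1ccc(OC)cc1OC)[C@H]2C(=O)CC(=O)CC1=CC(=O)OC(C)(C)O1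
A7 | alternative 3 | trans-2-(4-methoxyphenyl)-3-(unit 2 aryl)-6-[(E)-4-methoxystyryl]-3,5,6,7-tetrahydrobenzofuran-4(2H)-one, C6 unassigned | COc1ccc(/C=C/C2CC(=O)C3=C(C2)O[C@H](c2ccc(OC)cc2)[C@H]3c2cc(OC)c3c(c2)O[C@H](c2ccc(OC)cc2OC)[C@H]3c2cc(OC)cc(OC)c2)cc1
A8 | alternative 3 | trans-1-(4-methoxyphenyl)-2-(unit 2 aryl)-6-[(E)-4-methoxystyryl]spiro[2.5]octane-4,8-dione, C6 unassigned | COc1ccc(/C=C/C2CC(=O)C3(C(=O)C2)[C@H](c2ccc(OC)cc2)[C@H]3c2cc(OC)c3c(c2)O[C@H](c2ccc(OC)cc2OC)[C@H]3c2cc(OC)cc(OC)c2)cc1
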